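**Retrosynthetic overview**

1. The C3–O ester bond is cut first: a decalin ketol and (2E,5R)-5-(angeloyloxy)hex-2-enoic acid are joined late with inversion at C3; the acid comes from (R)-pent-4-en-2-ol, angelic acid and acrylic acid.
2. Ring A (C5–C10) is opened at C8–C9 and C7–C11. The α-ketol C8(=O)–C9(OH), with the isopropenyl-bearing C7 next to C8, is treated as a nitro-aldol product with C8 at the nitro level. A C7=C8 nitroalkene on a monocyclic ring B aldehyde takes up the isopropenyl group at C7, and the C8 nitronate then closes ring A on the C9 aldehyde. In the cis-fused decalin the C7, C8 and C9 substituents are all equatorial, so the reversible closure should correct itself; a Nef reaction then turns C8 into the ketone.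
3. Ring B (C1–C5, C10) comes from an enantioselective Michael/aldol annulation that sets C10. The allyl group (C6–C8) and the C5 methyl group enter by two cuprate additions; the second goes anti to the C10 side chain and is trapped with MeI to set C4.
4. Order of ring formation: ring B in step 1, ring A in step 7.

Key step: step 7

Remark (numbering): eremophilane numbering is used for the carbocycle and its monocyclic precursors (ring B = C1–C5 and C10; ring A = C5–C10; C11–C13 = isopropenyl on C7); β is the face carrying the C4 and C5 methyl groups.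

Remark (assumption): (R)-BINAP is taken as the ligand antipode that gives the (7R) adduct in step 7; if the other antipode is needed it is used instead, and a minor C7 epimer would converge after step 10, where C7 is epimerisable and the 7β-equatorial isomer is the stable one.

Abbreviations: TBS = tert-butyldimethylsilyl, TMS = trimethylsilyl, TES = triethylsilyl, DMP = Dess–Martin periodinane, DIAD = diisopropyl azodicarboxylate, cod = cycloocta-1,5-diene.

**Route**

Step 1
Reactants: 1 3-[(tert-butyldimethylsilyl)oxy]propanal; 2 but-3-en-2-one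
Product: 4 (4S)-4-{[(tert-butyldimethylsilyl)oxy]methyl}cyclohex-2-en-1-one, via keto-aldehyde 3 (not isolated)
Conditions: (R)-2-[methoxy(diphenyl)methyl]pyrrolidine (5 mol %), ethyl 3,4-dihydroxybenzoate (20 mol %), neat, 4 °C; then TsOH·H2O (10 mol %), toluene, 40 °C
Reagents that add atoms: none
Why: Enamine-mediated Michael addition to the enone, in which the diarylmethyl group shields one enamine face and sets C10, is followed by acid-catalysed intramolecular aldol condensation (Robinson-type annulation) that closes ring B without touching the stereocentre.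

Step 2
Reactants: 4 (4S)-4-{[(tert-butyldimethylsilyl)oxy]methyl}cyclohex-2-en-1-one
Product: 6 (4S)-4-{[(tert-butyldimethylsilyl)oxy]methyl}-3-(prop-2-en-1-yl)cyclohex-2-en-1-one, via trimethylsilyl enol ether 5 (not isolated)
Conditions: allylMgBr, CuBr·SMe2 (10 mol %), TMSCl, THF, −78 °C; then Pd(OAc)2 (1.1 equiv), MeCN, rt
Reagents that add atoms: allylmagnesium bromide C=CC[Mg]Br
Why: Copper-catalysed 1,4-addition with TMSCl trapping and Saegusa–Ito oxidation of the regiodefined silyl enol ether should return the enone with the allyl group (C6–C8) on C5, the transient C5 stereocentre of 5 being erased.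

Step 3
Reactants: 6 (4S)-4-{[(tert-butyldimethylsilyl)oxy]methyl}-3-(prop-2-en-1-yl)cyclohex-2-en-1-one
Product: 8 (2R,3S,4S)-4-{[(tert-butyldimethylsilyl)oxy]methyl}-2,3-dimethyl-3-(prop-2-en-1-yl)cyclohexan-1-one, via lithium enolate 7 (not isolated)
Conditions: Me2CuLi (from MeLi and CuI), Et2O, −20 → 0 °C; then MeI, HMPA, THF, −40 → 0 °C
Reagents that add atoms: lithium dimethylcuprate [Li+].C[Cu-]C; iodomethane CI
Why: Conjugate addition of the Gilman cuprate anti to the C10 CH2OTBS group creates quaternary C5 with methyl trans and allyl cis to C9, and the enolate is methylated by axial attack anti to the axial allyl group (half-chair with equatorial CH2OTBS), which should set C4 with the two methyl groups cis (conjugate addition–enolate alkylation).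

Step 4
Reactants: 8 (2R,3S,4S)-4-{[(tert-butyldimethylsilyl)oxy]methyl}-2,3-dimethyl-3-(prop-2-en-1-yl)cyclohexan-1-one
Product: 9 (2R,3S,4S)-4-{[(tert-butyldimethylsilyl)oxy]methyl}-2,3-dimethyl-3-[(2E)-3-nitroprop-2-en-1-yl]cyclohexan-1-one
Conditions: AgNO2 (3 equiv), TEMPO (1 equiv), 4 Å molecular sieves, 1,2-dichloroethane, 70 °C
Reagents that add atoms: silver nitrite [Ag+].[O-]N=O
Why: Radical nitration of the terminal olefin: the NO2 radical adds to the terminal carbon C8 and TEMPO-assisted hydrogen abstraction should give the conjugated (E)-nitroalkene, with the ketone and silyl ether inert.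

Step 5
Reactants: 9 (2R,3S,4S)-4-{[(tert-butyldimethylsilyl)oxy]methyl}-2,3-dimethyl-3-[(2E)-3-nitroprop-2-en-1-yl]cyclohexan-1-one
Product: 10 (2R,3S,4S)-4-(hydroxymethyl)-2,3-dimethyl-3-[(2E)-3-nitroprop-2-en-1-yl]cyclohexan-1-one
Conditions: HF·pyridine, THF, 0 °C → rt
Reagents that add atoms: none
Why: Fluoride-driven desilylation under mildly acidic, base-free conditions should free the C9 alcohol while sparing the nitroalkene and the epimerisable C4.

Step 6
Reactants: 10 (2R,3S,4S)-4-(hydroxymethyl)-2,3-dimethyl-3-[(2E)-3-nitroprop-2-en-1-yl]cyclohexan-1-one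
Product: 11 (1S,2S,3R)-2,3-dimethyl-2-[(2E)-3-nitroprop-2-en-1-yl]-4-oxocyclohexane-1-carbaldehyde
Conditions: DMP, CH2Cl2, 0 °C → rt
Reagents that add atoms: none
Why: Dess–Martin oxidation gives the aldehyde under neutral conditions, so C10 (α to the new aldehyde and next to quaternary C5) should not epimerise.

Step 7
Reactants: 11 (1S,2S,3R)-2,3-dimethyl-2-[(2E)-3-nitroprop-2-en-1-yl]-4-oxocyclohexane-1-carbaldehyde
Product: 13 (4R,5S,7R,8R,9R,10S)-9-hydroxy-8-nitroeremophil-11-en-3-one (cis-fused; 7β-isopropenyl; 8α-nitro; 9β-hydroxy), via nitro aldehyde 12 (not isolated)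
Conditions: 2-isopropenyl-4,4,5,5-tetramethyl-1,3,2-dioxaborolane (2 equiv), [Rh(OH)(cod)]2 (3 mol %), (R)-BINAP (7 mol %), 1,4-dioxane/H2O 10:1, 50 °C; then Et3N (0.5 equiv), rt
Reagents that add atoms: 2-isopropenyl-4,4,5,5-tetramethyl-1,3,2-dioxaborolane C=C(C)B1OC(C)(C)C(C)(C)O1
Why: Proposed new method: a rhodium-catalysed conjugate alkenylation/nitro-aldol domino in which the isopropenyl group is transmetalated from boron to the hydroxorhodium–BINAP complex, 1,4-insertion of the C7=C8 nitroalkene gives a rhodium nitronate that is hydrolysed to nitro aldehyde 12, and the nitronate regenerated by Et3N adds to the C9 aldehyde; the closest known reaction types are the rhodium/BINAP-catalysed asymmetric 1,4-addition of aryl- and alkenylboron reagents to nitroalkenes, rhodium-catalysed tandem conjugate addition–aldol cyclisations and amine-mediated domino Michael/Henry cyclisations. Ring A is closed by 6-exo-trig attack of the C8 nitronate carbon on the aldehyde carbon C9 (C8–C9 bond), and the C7–C11 bond is made in the same pot. C7 is set by the chiral ligand (7R, isopropenyl β), while C8 and C9 are set under thermodynamic control because the nitro-aldol step is reversible: in the cis-fused decalin, whose conformation is fixed by ring B, the isopropenyl, nitro and hydroxyl groups should all end up equatorial (8α-nitro, 9β-hydroxy, H9 trans-diaxial to H10). The step needs chemoselectivity of the alkenylrhodium species for the nitroalkene over the aldehyde and the ketone, which the much higher acceptor reactivity of the nitroalkene and the neopentyl-type hindrance of the C9 aldehyde next to quaternary C5 should secure. It also needs closure onto C9 and not onto the C3 ketone, secured by the higher electrophilicity of the aldehyde and the unfavourable, reversible nitro-aldol addition to ketones; the weak base should not enolise the aldehyde, so C10 and the cis ring fusion are kept.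

Step 8
Reactants: 13 (4R,5S,7R,8R,9R,10S)-9-hydroxy-8-nitroeremophil-11-en-3-one
Product: 14 (4R,5S,7R,8R,9R,10S)-8-nitro-9-[(triethylsilyl)oxy]eremophil-11-en-3-one
Conditions: TESCl, imidazole, DMF, 0 °C → rt
Reagents that add atoms: chlorotriethylsilane CC[Si](Cl)(CC)CC
Why: Silylation of the secondary C9 hydroxyl under imidazole conditions that do not enolise the C3 ketone blocks retro-nitroaldol and masks the C9 hydroxyl for the later Mitsunobu step.

Step 9
Reactants: 14 (4R,5S,7R,8R,9R,10S)-8-nitro-9-[(triethylsilyl)oxy]eremophil-11-en-3-one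
Product: 15 (3S,4R,5R,7R,8R,9R,10S)-8-nitro-9-[(triethylsilyl)oxy]eremophil-11-en-3-ol (3β-hydroxy; axial)
Conditions: LiBH(s-Bu)3, THF, −78 °C; then H2O
Reagents that add atoms: none
Why: The bulky borohydride should attack the C3 ketone along the equatorial trajectory, because the axial C5 methyl group blocks axial attack in the conformationally locked cis-decalin, giving the axial 3β-alcohol (cis to the C4 methyl) that is the substrate for inversion.

Step 10
Reactants: 15 (3S,4R,5R,7R,8R,9R,10S)-8-nitro-9-[(triethylsilyl)oxy]eremophil-11-en-3-ol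
Product: 17 (3S,4R,5R,7R,9R,10S)-3-hydroxy-9-[(triethylsilyl)oxy]eremophil-11-en-8-one, via sodium nitronate 16 (not isolated)
Conditions: NaOMe (1.05 equiv), MeOH, 0 °C; then TiCl3 (aq), NH4OAc, THF/H2O, 0 °C → rt
Reagents that add atoms: water O
Why: Reductive Nef reaction: the nitronate is reduced by TiCl3 to the imine, which hydrolyses to the C8 ketone; C7 becomes epimerisable but already carries the favoured equatorial isopropenyl group, and the C9 silyl ether prevents retro-nitroaldol and enediol isomerisation of the α-ketol.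

Step 11
Reactants: 18 (2R)-pent-4-en-2-ol; 19 (2Z)-2-methylbut-2-enoic acid (angelic acid)
Product: 21 (2R)-pent-4-en-2-yl (2Z)-2-methylbut-2-enoate, via mixed anhydride 20 (not isolated)
Conditions: 2,4,6-trichlorobenzoyl chloride, Et3N, toluene, rt; then 18, toluene, 80 °C
Reagents that add atoms: none
Why: Yamaguchi mixed-anhydride esterification without DMAP acylates the alcohol with retention at carbon and is the established way to make angelates without Z to E isomerisation.

Step 12
Reactants: 21 (2R)-pent-4-en-2-yl (2Z)-2-methylbut-2-enoate; 22 prop-2-enoic acid (acrylic acid)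
Product: 23 (2E,5R)-5-{[(2Z)-2-methylbut-2-enoyl]oxy}hex-2-enoic acid
Conditions: acrylic acid (3 equiv), second-generation Hoveyda–Grubbs catalyst RuCl2(H2IMes)(=CH–C6H4–2-O-i-Pr) (5 mol %), CH2Cl2, 40 °C
Reagents that add atoms: none
Why: Olefin cross-metathesis of the terminal alkene with acrylic acid should give the (E)-enoic acid, the trisubstituted electron-poor angelate olefin taking no part.

Step 13
Reactants: 17 (3S,4R,5R,7R,9R,10S)-3-hydroxy-9-[(triethylsilyl)oxy]eremophil-11-en-8-one; 23 (2E,5R)-5-{[(2Z)-2-methylbut-2-enoyl]oxy}hex-2-enoic acid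
Product: 24 (3R,4R,5R,7R,9R,10S)-8-oxo-9-[(triethylsilyl)oxy]eremophil-11-en-3-yl (2E,5R)-5-{[(2Z)-2-methylbut-2-enoyl]oxy}hex-2-enoate
Conditions: PPh3, DIAD, toluene, 0 °C → rt
Reagents that add atoms: none
Why: Mitsunobu esterification: the axial 3β-alcohol is activated as the oxyphosphonium ion and displaced by the carboxylate with inversion (SN2), which attaches the side chain and sets the equatorial 3α (3R) configuration in one operation.

Step 14
Reactants: 24 (3R,4R,5R,7R,9R,10S)-8-oxo-9-[(triethylsilyl)oxy]eremophil-11-en-3-yl (2E,5R)-5-{[(2Z)-2-methylbut-2-enoyl]oxy}hex-2-enoate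
Product: 25 (3R,4R,5R,7R,9R,10S)-9-hydroxy-8-oxoeremophil-11-en-3-yl (2E,5R)-5-{[(2Z)-2-methylbut-2-enoyl]oxy}hex-2-enoate (CNP0210874.1)
Conditions: HF·pyridine, THF, 0 °C
Reagents that add atoms: none
Why: Mild fluoride cleavage of the α-silyloxy ketone frees the C9 hydroxyl without base, so neither the β,γ-unsaturated ketone nor the 5-acyloxy enoate should isomerise or eliminate.

**Compound list**

1 | 3-[(tert-butyldimethylsilyl)oxy]propanal | O=CCCO[Si](C)(C)C(C)(C)C | starting material
2 | but-3-en-2-one (methyl vinyl ketone) | CC(=O)C=C | starting material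
3 | (2R)-2-{[(tert-butyldimethylsilyl)oxy]methyl}-5-oxohexanal | CC(=O)CC[C@@H](C=O)CO[Si](C)(C)C(C)(C)C | intermediate
4 | (4S)-4-{[(tert-butyldimethylsilyl)oxy]methyl}cyclohex-2-en-1-one | O=C1C=C[C@@H](CO[Si](C)(C)C(C)(C)C)CC1 | intermediate
5 | tert-butyl{[(1S,2R)-2-allyl-4-(trimethylsilyloxy)cyclohex-3-en-1-yl]methoxy}dimethylsilane (allyl trans to CH2OTBS) | C=CC[C@H]1C=C(O[Si](C)(C)C)CC[C@@H]1CO[Si](C)(C)C(C)(C)C | intermediate
6 | (4S)-4-{[(tert-butyldimethylsilyl)oxy]methyl}-3-(prop-2-en-1-yl)cyclohex-2-en-1-one | C=CCC1=CC(=O)CC[C@@H]1CO[Si](C)(C)C(C)(C)C | intermediate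
7 | lithium (3S,4S)-4-{[(tert-butyldimethylsilyl)oxy]methyl}-3-methyl-3-(prop-2-en-1-yl)cyclohex-1-en-1-olate | C=CC[C@@]1(C)[C@H](CCC([O-])=C1)CO[Si](C)(C)C(C)(C)C.[Li+] | intermediate
8 | (2R,3S,4S)-4-{[(tert-butyldimethylsilyl)oxy]methyl}-2,3-dimethyl-3-(prop-2-en-1-yl)cyclohexan-1-one | C=CC[C@@]1(C)[C@H](CCC(=O)[C@@H]1C)CO[Si](C)(C)C(C)(C)C | intermediate
9 | (2R,3S,4S)-4-{[(tert-butyldimethylsilyl)oxy]methyl}-2,3-dimethyl-3-[(2E)-3-nitroprop-2-en-1-yl]cyclohexan-1-one | [O-][N+](=O)/C=C/C[C@@]1(C)[C@H](CCC(=O)[C@@H]1C)CO[Si](C)(C)C(C)(C)C | intermediate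
10 | (2R,3S,4S)-4-(hydroxymethyl)-2,3-dimethyl-3-[(2E)-3-nitroprop-2-en-1-yl]cyclohexan-1-one | [O-][N+](=O)/C=C/C[C@@]1(C)[C@H](CCC(=O)[C@@H]1C)CO | intermediate
11 | (1S,2S,3R)-2,3-dimethyl-2-[(2E)-3-nitroprop-2-en-1-yl]-4-oxocyclohexane-1-carbaldehyde | [O-][N+](=O)/C=C/C[C@@]1(C)[C@H](CCC(=O)[C@@H]1C)C=O | intermediate
12 | (1S,2S,3R)-2,3-dimethyl-2-[(2R)-3-methyl-2-(nitromethyl)but-3-en-1-yl]-4-oxocyclohexane-1-carbaldehyde | C=C(C)[C@H](C[N+](=O)[O-])C[C@@]1(C)[C@H](CCC(=O)[C@@H]1C)C=O | intermediate
13 | (4R,5S,7R,8R,9R,10S)-9-hydroxy-8-nitroeremophil-11-en-3-one (cis-fused; 4β,5β-dimethyl; 7β-isopropenyl; 8α-nitro; 9β-hydroxy; 10β-H) | C=C(C)[C@H]1C[C@@]2(C)[C@H](CCC(=O)[C@@H]2C)[C@@H](O)[C@@H]1[N+](=O)[O-] | intermediate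
14 | (4R,5S,7R,8R,9R,10S)-8-nitro-9-[(triethylsilyl)oxy]eremophil-11-en-3-one | C=C(C)[C@H]1C[C@@]2(C)[C@H](CCC(=O)[C@@H]2C)[C@@H](O[Si](CC)(CC)CC)[C@@H]1[N+](=O)[O-] | intermediate
15 | (3S,4R,5R,7R,8R,9R,10S)-8-nitro-9-[(triethylsilyl)oxy]eremophil-11-en-3-ol (3β-hydroxy) | C=C(C)[C@H]1C[C@@]2(C)[C@H](CC[C@H](O)[C@@H]2C)[C@@H](O[Si](CC)(CC)CC)[C@@H]1[N+](=O)[O-] | intermediate
16 | sodium nitronate of 15 (C8 aci-nitro salt) | C=C(C)[C@H]1C[C@@]2(C)[C@H](CC[C@H](O)[C@@H]2C)[C@@H](O[Si](CC)(CC)CC)C1=[N+]([O-])[O-].[Na+] | intermediate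
17 | (3S,4R,5R,7R,9R,10S)-3-hydroxy-9-[(triethylsilyl)oxy]eremophil-11-en-8-one | C=C(C)[C@H]1C[C@@]2(C)[C@H](CC[C@H](O)[C@@H]2C)[C@@H](O[Si](CC)(CC)CC)C1=O | intermediate
18 | (2R)-pent-4-en-2-ol | C=CC[C@@H](C)O | starting material
19 | (2Z)-2-methylbut-2-enoic acid (angelic acid) | O=C(O)/C(C)=C\C | starting material
20 | (2Z)-2-methylbut-2-enoic 2,4,6-trichlorobenzoic anhydride | O=C(OC(=O)/C(C)=C\C)c1c(Cl)cc(Cl)cc1Cl | intermediate
21 | (2R)-pent-4-en-2-yl (2Z)-2-methylbut-2-enoate | C=CC[C@@H](C)OC(=O)/C(C)=C\C | intermediate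
22 | prop-2-enoic acid (acrylic acid) | C=CC(=O)O | starting material
23 | (2E,5R)-5-{[(2Z)-2-methylbut-2-enoyl]oxy}hex-2-enoic acid | OC(=O)/C=C/C[C@@H](C)OC(=O)/C(C)=C\C | intermediate
24 | (3R,4R,5R,7R,9R,10S)-8-oxo-9-[(triethylsilyl)oxy]eremophil-11-en-3-yl (2E,5R)-5-{[(2Z)-2-methylbut-2-enoyl]oxy}hex-2-enoate | C=C(C)[C@H]1C[C@@]2(C)[C@H](CC[C@@H](OC(=O)/C=C/C[C@@H](C)OC(=O)/C(C)=C\C)[C@@H]2C)[C@@H](O[Si](CC)(CC)CC)C1=O | intermediate
25 | (3R,4R,5R,7R,9R,10S)-9-hydroxy-8-oxoeremophil-11-en-3-yl (2E,5R)-5-{[(2Z)-2-methylbut-2-enoyl]oxy}hex-2-enoate (CNP0210874.1) | C=C(C)[C@H]1C[C@@]2(C)[C@H](CC[C@@H](OC(=O)/C=C/C[C@@H](C)OC(=O)/C(C)=C\C)[C@@H]2C)[C@@H](O)C1=O | target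

**Step count and risks**

Total: 14 steps. Longest linear sequence: 12 steps (steps 1–10, 13 and 14); steps 11 and 12 build the side-chain acid.

Steps most likely to fail:

Step 7 (proposed new method). What may go wrong: competing 1,2-addition of the alkenylrhodium species to the unprotected aldehyde, protodeboronation outrunning the conjugate addition, or enolisation of the open-chain aldehyde with loss of the C10 configuration during equilibration. The fallback separates the two bond formations and uses known chemistry. It sets out from 9: rhodium/BINAP-catalysed asymmetric conjugate addition of the same isopropenylboronate to the silyl ether, where no aldehyde is present, should give (2R,3S,4S)-4-{[(tert-butyldimethylsilyl)oxy]methyl}-2,3-dimethyl-3-[(2R)-3-methyl-2-(nitromethyl)but-3-en-1-yl]cyclohexan-1-one F1. HF·pyridine then gives (2R,3S,4S)-4-(hydroxymethyl)-2,3-dimethyl-3-[(2R)-3-methyl-2-(nitromethyl)but-3-en-1-yl]cyclohexan-1-one F2, and Dess–Martin oxidation gives 12, isolated this time. Et3N in CH2Cl2 closes ring A by the intramolecular Henry reaction, and the fallback comes back to the route at 13.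

Step 13. What may go wrong: elimination of the activated axial oxyphosphonium intermediate to a ring B olefin outrunning the slow substitution at the hindered C3, or return of unreacted alcohol. The fallback replaces the redox condensation by sulfonate displacement. It sets out from 17: chloromethanesulfonyl chloride and pyridine give the 3β-chloromethanesulfonate of 17 F3, which is displaced with inversion by the caesium salt of 23 (Cs2CO3, 18-crown-6, toluene, 60 °C), and the fallback comes back to the route at 24.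

Step 10. What may go wrong: β-elimination of triethylsilanolate from the nitronate to a C8=C9 nitroalkene, or stalling of the reduction at the oxime stage. The fallback avoids a free nitronate. It sets out from 15: SnCl2·2H2O, PhSH and Et3N reduce the secondary nitro group to the C8 oxime of 17 F4, and oxime exchange with aqueous glyoxylic acid releases the ketone, so the fallback comes back to the route at 17.

Further compounds
F1 | step 7 | (2R,3S,4S)-4-{[(tert-butyldimethylsilyl)oxy]methyl}-2,3-dimethyl-3-[(2R)-3-methyl-2-(nitromethyl)but-3-en-1-yl]cyclohexan-1-one | C=C(C)[C@H](C[N+](=O)[O-])C[C@@]1(C)[C@H](CCC(=O)[C@@H]1C)CO[Si](C)(C)C(C)(C)C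
F2 | step 7 | (2R,3S,4S)-4-(hydroxymethyl)-2,3-dimethyl-3-[(2R)-3-methyl-2-(nitromethyl)but-3-en-1-yl]cyclohexan-1-one | C=C(C)[C@H](C[N+](=O)[O-])C[C@@]1(C)[C@H](CCC(=O)[C@@H]1C)CO
F3 | step 13 | (3S,4R,5R,7R,9R,10S)-8-oxo-9-[(triethylsilyl)oxy]eremophil-11-en-3-yl chloromethanesulfonate | C=C(C)[C@H]1C[C@@]2(C)[C@H](CC[C@H](OS(=O)(=O)CCl)[C@@H]2C)[C@@H](O[Si](CC)(CC)CC)C1=O
F4 | step 10 | (3S,4R,5R,7R,9R,10S)-8-(hydroxyimino)-9-[(triethylsilyl)oxy]eremophil-11-en-3-ol | C=C(C)[C@H]1C[C@@]2(C)[C@H](CC[C@H](O)[C@@H]2C)[C@@H](O[Si](CC)(CC)CC)C1=NO
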